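The data are simulated with constants of no real substance, noise included.

**A small charge.** The theta flask holds a quarter of beta's substrate and a quarter of its reagent, with the same free catalyst.

| flask | substrate | reagent | free catalyst | time |
|---|---|---|---|---|
| beta | 0.0800 M | 0.160 M | 8.00 × 10⁻⁴ M |  |
| zeta | 0.0800 M | 0.160 M | 4.00 × 10⁻⁴ M |  |
| gamma | 0.0800 M | 0.240 M | 8.00 × 10⁻⁴ M |  |
| alpha | 0.240 M | 0.160 M | 8.00 × 10⁻⁴ M |  |
| theta | 0.0200 M | 0.0400 M | 8.00 × 10⁻⁴ M | 110 min |

- beta run (time / min: [substrate] / M): 18: 0.05198; 37: 0.03378; 55: 0.02340; 73: 0.01654; 92: 0.01209; 110: 0.00952
- zeta run (time / min: [substrate] / M): 18: 0.06326; 37: 0.04946; 55: 0.03952; 73: 0.03207; 92: 0.02547; 110: 0.02117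
- gamma run (time / min: [substrate] / M): 18: 0.04644; 37: 0.02790; 55: 0.01862; 73: 0.01337; 92: 0.00962; 110: 0.00774
- alpha run (time / min: [substrate] / M): 18: 0.19434; 37: 0.16079; 55: 0.13885; 73: 0.12302; 92: 0.11078; 110: 0.10268

(readings scatter by 2 × 10⁻⁴ M)

- order of the initial rate in [substrate], near the charge of the beta run, the rate being that where two percent of its substrate are target (one fixed amount of target, the same in the runs compared)
- order of the initial rate in [free catalyst], near the charge of the beta run, the rate being that where two percent of its substrate are target
- substrate in the theta run at 110 min, as a share of the substrate charged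

- Overall: substrate + reagent -> target, with free catalyst as catalyst.
- Constant volume, constant temperature.
- The analysis sees a species whether free or bound.
- An order is taken over about fifteen percent of the charge, up and down.

**Early orders.** My own reading uses the first 18 min. Tripling substrate in the alpha run gives an order of 0.444, and raising reagent in the gamma run gives 0.445. Their sum is 0.889. I take the sum as near one, so dilution at a fixed ratio of substrate to reagent should leave the fractional rate almost unchanged. The zeta run gives a catalyst order of 0.877.

**One number.** The beta run fell by 0.924 decades in 110 min. Decades here mean the base-ten logarithm of charge over remainder. If theta falls as far, it keeps 11.9 % of its substrate, and that is my reckoning.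

**The test.** Beta's decades over zeta's are 1.84 at 18 min but 1.60 at 110 min. That ratio drifts, so one number may not carry over to theta. No run shows that dilution.

**The forecast.** It gave 0.5 and 0.88, and for theta 4.5 %, lower than my share, because “it has far less target”.

**The result.**

    free catalyst + substrate ⇌ catalyst-substrate complex (74.40 M⁻¹ min⁻¹, 0.2706 min⁻¹)
    catalyst-substrate complex + reagent → target + free catalyst (25.80 M⁻¹ min⁻¹)
    2 free catalyst → 2 spent catalyst (34.62 M⁻¹ min⁻¹)
    substrate + reagent → target (0.01092 M⁻¹ min⁻¹)

The orders are 0.49 and 0.92, and theta keeps 19.9 %, more than either reckoning. The uncatalysed turning of substrate and reagent shifts that share by under one percentage point. Theta thus fell 0.702 decades, 0.760 of beta's. Beta's decades, spread evenly over 110 min and cut to half for zeta's catalyst, put zeta's target at half of its charge after 71.6 min. The zeta run got there sooner, at 54.0 min.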